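The flavan C-ring is closed last, at C4–C4a, instead of joining two finished flavonoids. The flavonol A-ring is a 3,4,5-trioxygenated aryl whose C5 (para to O8, meta to O7 and O1) carries flavan C4; C4 is therefore taken from the formyl carbon of a gallaldehyde, and the 4→5 link needs no substitution on a flavonol. In the key step the single free ortho carbon of an open-chain 2,3-bis(benzyloxy)phenyl ether (future C4a, para to O7) opens a trans-1,3-diaryl-epoxide at its benzylic carbon with inversion, which forms the pyran ring and completes the 2,3-cis-3,4-trans triad in one operation. The flavonol is annulated afterwards onto an ortho-bromine handle.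

Key step: step 7

Remark: building blocks 1, 3, 7 and 15 are taken as commercial benzyl ethers (each is otherwise one benzylation from the commercial phenol); flavan locants (O1, C2, C3, C4, C4a) are used for the matching atoms of open-chain intermediates, and primed locants for the flavonol unit.

Step 1
Reactants: 1 3,4,5-tris(benzyloxy)benzaldehyde
Product: 2 2-bromo-3,4,5-tris(benzyloxy)benzaldehyde
Conditions: NBS, MeCN, rt, dark
Reagents that add atoms: N-bromosuccinimide, O=C1CCC(=O)N1Br
Why: Electrophilic aromatic bromination, for which the two equivalent free ring positions are each ortho and para to a benzyloxy group as in other 3,4,5-trialkoxybenzaldehydes; ionic conditions in the dark should leave the benzylic CH2 groups alone.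

Step 2
Reactants: 2 2-bromo-3,4,5-tris(benzyloxy)benzaldehyde; 3 1-[3,4-bis(benzyloxy)phenyl]ethanone
Product: 4 (E)-1-[3,4-bis(benzyloxy)phenyl]-3-[2-bromo-3,4,5-tris(benzyloxy)phenyl]prop-2-en-1-one
Conditions: KOH (50% aq.), EtOH/THF, rt
Reagents that add atoms: none
Why: Claisen–Schmidt aldol condensation of a methyl ketone with a non-enolisable aldehyde, in which E1cB dehydration should give the (E)-enone.

Step 3
Reactants: 4 (E)-chalcone
Product: 5 [3,4-bis(benzyloxy)phenyl][(2R,3S)-3-[2-bromo-3,4,5-tris(benzyloxy)phenyl]oxiran-2-yl]methanone (trans-epoxy ketone)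
Conditions: poly-L-leucine, urea–H2O2, DBU, THF, rt
Reagents that add atoms: hydrogen peroxide (as its urea adduct), OO
Why: Juliá–Colonna epoxidation (Weitz–Scheffer hydroperoxide addition within the helical peptide), for which poly-L-leucine is expected to give the trans-(2R,3S)-epoxy ketone as with other chalcones, fixing the future C3 and the epoxide carbon that becomes C4.

Step 4
Reactants: 5 trans-(2R,3S)-epoxy ketone
Product: 6 (S)-[3,4-bis(benzyloxy)phenyl][(2S,3S)-3-[2-bromo-3,4,5-tris(benzyloxy)phenyl]oxiran-2-yl]methanol (erythro epoxy alcohol)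
Conditions: NaBH4, CeCl3·7H2O, MeOH/THF, −78 °C
Reagents that add atoms: none
Why: Cerium-mediated (Luche-type) chelation-controlled borohydride reduction, in which the metal bridges the carbonyl and epoxide oxygens and hydride enters from the side of the α-hydrogen, should give the erythro alcohol with (S) configuration at the carbinol carbon and leave the epoxide and aryl bromide untouched at −78 °C.

Step 5
Reactants: 7 2,3-bis(benzyloxy)benzaldehyde
Product: 9 2,3-bis(benzyloxy)phenol, via aryl formate 8 (not isolated)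
Conditions: mCPBA, CH2Cl2, rt; then K2CO3 (cat.), MeOH, rt
Reagents that add atoms: meta-chloroperbenzoic acid, O=C(OO)c1cccc(Cl)c1
Why: Dakin-type Baeyer–Villiger oxidation, in which the electron-rich ortho-alkoxyaryl group migrates to oxygen to give the aryl formate, followed by methanolysis to the phenol.

Step 6
Reactants: 6 erythro epoxy alcohol; 9 2,3-bis(benzyloxy)phenol
Product: 10 1-{(R)-[3,4-bis(benzyloxy)phenyl][(2R,3S)-3-[2-bromo-3,4,5-tris(benzyloxy)phenyl]oxiran-2-yl]methoxy}-2,3-bis(benzyloxy)benzene (threo epoxy aryl ether; C2 R, C3 R, C4 S in flavan locants)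
Conditions: PPh3, DIAD, toluene, 0 °C to rt
Reagents that add atoms: none
Why: Mitsunobu etherification, in which the phenol should displace the oxyphosphonium with SN2 inversion to turn the (S)-carbinol into the (R)-aryl ether (threo to the epoxide oxygen, as needed for 2,3-cis), the neighbouring epoxide oxygen and the non-polar cold medium being relied on to suppress ionisation of the electron-rich benzylic centre.

Step 7
Reactants: 10 threo epoxy aryl ether
Product: 11 (2R,3R,4R)-7,8-bis(benzyloxy)-2-[3,4-bis(benzyloxy)phenyl]-4-[2-bromo-3,4,5-tris(benzyloxy)phenyl]chroman-3-ol (2,3-cis-3,4-trans; C4 is labelled R only because bromine raises the CIP rank of the aryl group, the geometry is that of C4 (S) in the target)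
Conditions: BF3·OEt2 (0.2 equiv), CH2Cl2 (0.01 M), −78 to −40 °C
Reagents that add atoms: none
Why: The Lewis acid binds the epoxide oxygen, the C–O bond at the benzylic carbon (future C4) loosens because the para-benzyloxy group of the bromo-trialkoxyphenyl ring stabilises positive charge there, and the tethered aryl ether attacks that carbon from the face opposite the departing oxygen, after which rearomatisation and proton transfer to the alkoxide release the catalyst. The closest known reaction type is the intramolecular Friedel–Crafts epoxy–arene cyclisation of aryl 3-arylglycidyl ethers to trans-4-arylchroman-3-ols. The pyran ring closes through C4–C4a in a 6-endo epoxide opening (a six-membered Friedel–Crafts alkylation). C4 is set by inversion at the epoxide carbon, so its aryl group ends trans to the C3 oxygen, and if the opening drifts towards a free benzylic cation, attack anti to the Lewis-acid-bound C3 oxygen should lead to the same 3,4-trans isomer; C2 and C3 are carried unchanged from 10 and are cis. The step needs 6-endo attack at C4 rather than 5-exo attack at C3, attack by the aryl ether ring rather than by the C2 aryl ring (which would give an indane), and survival of the benzylic C2–O bond; these rest on benzylic charge stabilisation at C4, on the ortho-oxygen/para-benzyloxy activation of the attacking carbon together with the strained 5-endo geometry open to the C2 aryl ring, and on catalytic acid at low temperature and high dilution. Regiochemistry on the A-ring is fixed because the ether has a single free ortho carbon, para to the future O7.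

Step 8
Reactants: 11 bromo-4-arylflavan-3-ol
Product: 13 1-{2,3,4-tris(benzyloxy)-6-[(2R,3R,4S)-7,8-bis(benzyloxy)-2-[3,4-bis(benzyloxy)phenyl]-3-hydroxychroman-4-yl]phenyl}ethanone, via enol ether 12 (not isolated)
Conditions: Pd2(dba)3, XPhos, CsF, tributyl(1-ethoxyvinyl)stannane, dioxane, 100 °C; then 1 M HCl, THF, rt
Reagents that add atoms: tributyl(1-ethoxyvinyl)stannane, CCCC[Sn](CCCC)(CCCC)C(=C)OCC; water, O
Why: Stille coupling with an acetyl-anion equivalent followed by mild hydrolysis of the enol ether, a bulky biarylphosphine being chosen because the bromide is flanked on both sides, and the neutral conditions leaving the free C3–OH and all stereocentres untouched.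

Step 9
Reactants: 13 aryl methyl ketone
Product: 14 1-{3,4-bis(benzyloxy)-2-hydroxy-6-[(2R,3R,4S)-7,8-bis(benzyloxy)-2-[3,4-bis(benzyloxy)phenyl]-3-hydroxychroman-4-yl]phenyl}ethanone
Conditions: MgBr2·OEt2, toluene/Et2O, 70 °C; aq. HCl work-up
Reagents that add atoms: none
Why: Chelation-controlled dealkylation, in which magnesium bridges the ketone oxygen and the one ortho ether oxygen and bromide removes only that benzyl group, should free the future O1' and leave the other six benzyl ethers.

Step 10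
Reactants: 14 2'-hydroxyacetophenone; 15 3,4-bis(benzyloxy)benzaldehyde
Product: 16 (E)-1-{3,4-bis(benzyloxy)-2-hydroxy-6-[(2R,3R,4S)-7,8-bis(benzyloxy)-2-[3,4-bis(benzyloxy)phenyl]-3-hydroxychroman-4-yl]phenyl}-3-[3,4-bis(benzyloxy)phenyl]prop-2-en-1-one
Conditions: KOH (50% aq.), EtOH/THF, rt
Reagents that add atoms: none
Why: Claisen–Schmidt condensation of the 2'-hydroxyacetophenone with a non-enolisable aldehyde should give the (E)-2'-hydroxychalcone, the secondary alcohol and the non-acidic C2 and C4 stereocentres being inert to hydroxide.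

Step 11
Reactants: 16 2'-hydroxychalcone
Product: 17 7,8-bis(benzyloxy)-2-[3,4-bis(benzyloxy)phenyl]-5-[(2R,3R,4S)-7,8-bis(benzyloxy)-2-[3,4-bis(benzyloxy)phenyl]-3-hydroxychroman-4-yl]-3-hydroxy-4H-chromen-4-one
Conditions: 30% H2O2, NaOH, MeOH/THF, 0 °C to rt
Reagents that add atoms: hydrogen peroxide, OO
Why: Algar–Flynn–Oyamada reaction, in which alkaline peroxide oxidises the enone, the phenoxide closes the pyranone ring at the β-carbon and further oxidation gives the 3-hydroxyflavone, without touching the stereocentres of the flavan unit.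

Step 12
Reactants: 17 octa-O-benzyl flavan–flavonol
Product: 18 2-(3,4-dihydroxyphenyl)-5-[(2R,3R,4S)-2-(3,4-dihydroxyphenyl)-3,7,8-trihydroxychroman-4-yl]-3,7,8-trihydroxy-4H-chromen-4-one (CNP0395591.1)
Conditions: H2 (1 atm), Pd(OH)2/C, THF/MeOH, rt, degassed solvents
Reagents that add atoms: none
Why: Hydrogenolysis of the eight aryl benzyl ethers over palladium, under which the cyclic benzylic C2–O1 bond of flavans and the flavonol C2=C3 bond are known to survive and no stereocentre is affected.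

Compound list
1 | 3,4,5-tris(benzyloxy)benzaldehyde | O=Cc1cc(OCc2ccccc2)c(OCc2ccccc2)c(OCc2ccccc2)c1 | starting material
2 | 2-bromo-3,4,5-tris(benzyloxy)benzaldehyde | O=Cc1cc(OCc2ccccc2)c(OCc2ccccc2)c(OCc2ccccc2)c1Br | intermediate
3 | 1-[3,4-bis(benzyloxy)phenyl]ethanone | CC(=O)c1ccc(OCc2ccccc2)c(OCc2ccccc2)c1 | starting material
4 | (E)-1-[3,4-bis(benzyloxy)phenyl]-3-[2-bromo-3,4,5-tris(benzyloxy)phenyl]prop-2-en-1-one | O=C(/C=C/c1cc(OCc2ccccc2)c(OCc2ccccc2)c(OCc2ccccc2)c1Br)c1ccc(OCc2ccccc2)c(OCc2ccccc2)c1 | intermediate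
5 | [3,4-bis(benzyloxy)phenyl][(2R,3S)-3-[2-bromo-3,4,5-tris(benzyloxy)phenyl]oxiran-2-yl]methanone | Brc1c(OCc2ccccc2)c(OCc2ccccc2)c(OCc2ccccc2)cc1[C@@H]3O[C@H]3C(=O)c1ccc(OCc2ccccc2)c(OCc2ccccc2)c1 | intermediate
6 | (S)-[3,4-bis(benzyloxy)phenyl][(2S,3S)-3-[2-bromo-3,4,5-tris(benzyloxy)phenyl]oxiran-2-yl]methanol (erythro) | Brc1c(OCc2ccccc2)c(OCc2ccccc2)c(OCc2ccccc2)cc1[C@@H]3O[C@H]3[C@@H](O)c1ccc(OCc2ccccc2)c(OCc2ccccc2)c1 | intermediate
7 | 2,3-bis(benzyloxy)benzaldehyde | O=Cc1cccc(OCc2ccccc2)c1OCc1ccccc1 | starting material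
8 | 2,3-bis(benzyloxy)phenyl formate | O=COc1cccc(OCc2ccccc2)c1OCc1ccccc1 | intermediate
9 | 2,3-bis(benzyloxy)phenol | Oc1cccc(OCc2ccccc2)c1OCc1ccccc1 | intermediate
10 | 1-{(R)-[3,4-bis(benzyloxy)phenyl][(2R,3S)-3-[2-bromo-3,4,5-tris(benzyloxy)phenyl]oxiran-2-yl]methoxy}-2,3-bis(benzyloxy)benzene | Brc1c(OCc2ccccc2)c(OCc2ccccc2)c(OCc2ccccc2)cc1[C@@H]3O[C@H]3[C@@H](c1ccc(OCc2ccccc2)c(OCc2ccccc2)c1)Oc1cccc(OCc2ccccc2)c1OCc1ccccc1 | intermediate
11 | (2R,3R,4R)-7,8-bis(benzyloxy)-2-[3,4-bis(benzyloxy)phenyl]-4-[2-bromo-3,4,5-tris(benzyloxy)phenyl]chroman-3-ol (2,3-cis-3,4-trans) | Brc1c(OCc2ccccc2)c(OCc2ccccc2)c(OCc2ccccc2)cc1[C@H]3c4ccc(OCc5ccccc5)c(OCc5ccccc5)c4O[C@H](c4ccc(OCc5ccccc5)c(OCc5ccccc5)c4)[C@@H]3O | intermediate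
12 | (2R,3R,4S)-7,8-bis(benzyloxy)-2-[3,4-bis(benzyloxy)phenyl]-4-[2-(1-ethoxyvinyl)-3,4,5-tris(benzyloxy)phenyl]chroman-3-ol | C=C(OCC)c1c(OCc2ccccc2)c(OCc2ccccc2)c(OCc2ccccc2)cc1[C@H]3c4ccc(OCc5ccccc5)c(OCc5ccccc5)c4O[C@H](c4ccc(OCc5ccccc5)c(OCc5ccccc5)c4)[C@@H]3O | intermediate
13 | 1-{2,3,4-tris(benzyloxy)-6-[(2R,3R,4S)-7,8-bis(benzyloxy)-2-[3,4-bis(benzyloxy)phenyl]-3-hydroxychroman-4-yl]phenyl}ethanone | CC(=O)c1c(OCc2ccccc2)c(OCc2ccccc2)c(OCc2ccccc2)cc1[C@H]3c4ccc(OCc5ccccc5)c(OCc5ccccc5)c4O[C@H](c4ccc(OCc5ccccc5)c(OCc5ccccc5)c4)[C@@H]3O | intermediate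
14 | 1-{3,4-bis(benzyloxy)-2-hydroxy-6-[(2R,3R,4S)-7,8-bis(benzyloxy)-2-[3,4-bis(benzyloxy)phenyl]-3-hydroxychroman-4-yl]phenyl}ethanone | CC(=O)c1c(O)c(OCc2ccccc2)c(OCc2ccccc2)cc1[C@H]3c4ccc(OCc5ccccc5)c(OCc5ccccc5)c4O[C@H](c4ccc(OCc5ccccc5)c(OCc5ccccc5)c4)[C@@H]3O | intermediate
15 | 3,4-bis(benzyloxy)benzaldehyde | O=Cc1ccc(OCc2ccccc2)c(OCc2ccccc2)c1 | starting material
16 | (E)-1-{3,4-bis(benzyloxy)-2-hydroxy-6-[(2R,3R,4S)-7,8-bis(benzyloxy)-2-[3,4-bis(benzyloxy)phenyl]-3-hydroxychroman-4-yl]phenyl}-3-[3,4-bis(benzyloxy)phenyl]prop-2-en-1-one | O=C(/C=C/c1ccc(OCc2ccccc2)c(OCc2ccccc2)c1)c1c(O)c(OCc2ccccc2)c(OCc2ccccc2)cc1[C@H]3c4ccc(OCc5ccccc5)c(OCc5ccccc5)c4O[C@H](c4ccc(OCc5ccccc5)c(OCc5ccccc5)c4)[C@@H]3O | intermediate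
17 | 7,8-bis(benzyloxy)-2-[3,4-bis(benzyloxy)phenyl]-5-[(2R,3R,4S)-7,8-bis(benzyloxy)-2-[3,4-bis(benzyloxy)phenyl]-3-hydroxychroman-4-yl]-3-hydroxy-4H-chromen-4-one | O=c1c(O)c(-c2ccc(OCc5ccccc5)c(OCc5ccccc5)c2)oc2c(OCc5ccccc5)c(OCc5ccccc5)cc([C@H]3c4ccc(OCc5ccccc5)c(OCc5ccccc5)c4O[C@H](c4ccc(OCc5ccccc5)c(OCc5ccccc5)c4)[C@@H]3O)c12 | intermediate
18 | 2-(3,4-dihydroxyphenyl)-5-[(2R,3R,4S)-2-(3,4-dihydroxyphenyl)-3,7,8-trihydroxychroman-4-yl]-3,7,8-trihydroxy-4H-chromen-4-one | O=c1c(O)c(-c2ccc(O)c(O)c2)oc2c(O)c(O)cc([C@H]3c4ccc(O)c(O)c4O[C@H](c4ccc(O)c(O)c4)[C@@H]3O)c12 | target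

Total step count: 12. Longest linear sequence: 11 steps (steps 1–4 and 6–12; step 5 is a one-step side branch).

Steps most likely to fail

Step 7 (key step). The epoxide opening may take the 5-exo course at C3, may be intercepted by the C2 aryl ring, or may be outrun by ionisation of the benzylic C2–O bond. The fallback changes the order of bond formation; it sets out from 6 (with 9) and comes back at 11, and so also bypasses step 6. The bromomagnesium phenoxide of 9 (EtMgBr, toluene) should alkylate at its only free ortho carbon with the benzylic epoxide carbon of 6, with metal-templated delivery and inversion. This should give the open-chain (1S,2R,3R)-3-[3,4-bis(benzyloxy)-2-hydroxyphenyl]-1-[3,4-bis(benzyloxy)phenyl]-3-[2-bromo-3,4,5-tris(benzyloxy)phenyl]propane-1,2-diol F1. The pyran ring would then be closed at O1–C2 by intramolecular Mitsunobu etherification (PPh3, DIAD, THF, 0 °C) with inversion at the benzylic carbinol, to give 11.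

Step 8. Oxidative addition at the doubly ortho-flanked C–Br bond may be too slow, so that protodebromination or catalyst decay wins. The fallback replaces the cross-coupling by polar organometallic chemistry; it sets out from 11 and comes back at 13. After deprotonation of the C3–OH (n-BuLi), bromine–lithium exchange (t-BuLi, THF, −78 °C) and addition to acetaldehyde should give 1-{2,3,4-tris(benzyloxy)-6-[(2R,3R,4S)-7,8-bis(benzyloxy)-2-[3,4-bis(benzyloxy)phenyl]-3-hydroxychroman-4-yl]phenyl}ethanol F2 as a pair of carbinol epimers. MnO2 (CH2Cl2, rt) should then oxidise only the benzylic alcohol, to give 13.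

Step 11. The phenoxide may open the intermediate chalcone epoxide at the α-carbon (5-exo), which diverts material to the aurone; this is a known course when the 6'-position is substituted. The fallback separates ring closure from C3 oxygenation; it sets out from 16 and comes back at 17. Oxidative cyclisation (cat. I2, DMSO, 110 °C) should give 7,8-bis(benzyloxy)-2-[3,4-bis(benzyloxy)phenyl]-5-[(2R,3R,4S)-7,8-bis(benzyloxy)-2-[3,4-bis(benzyloxy)phenyl]-3-hydroxychroman-4-yl]-4H-chromen-4-one F3. Epoxidation of its C2'=C3' bond with dimethyldioxirane (acetone/CH2Cl2, 0 °C) should give the flavone 2',3'-epoxide F4 (either epoxide face serves). Acid-catalysed opening and tautomerisation (cat. TsOH) should then give 17.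

Further compounds
F1 | step 7 | (1S,2R,3R)-3-[3,4-bis(benzyloxy)-2-hydroxyphenyl]-1-[3,4-bis(benzyloxy)phenyl]-3-[2-bromo-3,4,5-tris(benzyloxy)phenyl]propane-1,2-diol | Brc1c(OCc2ccccc2)c(OCc2ccccc2)c(OCc2ccccc2)cc1[C@@H](c1ccc(OCc2ccccc2)c(OCc2ccccc2)c1O)[C@@H](O)[C@@H](O)c1ccc(OCc2ccccc2)c(OCc2ccccc2)c1
F2 | step 8 | 1-{2,3,4-tris(benzyloxy)-6-[(2R,3R,4S)-7,8-bis(benzyloxy)-2-[3,4-bis(benzyloxy)phenyl]-3-hydroxychroman-4-yl]phenyl}ethanol (both carbinol epimers) | CC(O)c1c(OCc2ccccc2)c(OCc2ccccc2)c(OCc2ccccc2)cc1[C@H]3c4ccc(OCc5ccccc5)c(OCc5ccccc5)c4O[C@H](c4ccc(OCc5ccccc5)c(OCc5ccccc5)c4)[C@@H]3O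
F3 | step 11 | 7,8-bis(benzyloxy)-2-[3,4-bis(benzyloxy)phenyl]-5-[(2R,3R,4S)-7,8-bis(benzyloxy)-2-[3,4-bis(benzyloxy)phenyl]-3-hydroxychroman-4-yl]-4H-chromen-4-one | O=c1cc(-c2ccc(OCc5ccccc5)c(OCc5ccccc5)c2)oc2c(OCc5ccccc5)c(OCc5ccccc5)cc([C@H]3c4ccc(OCc5ccccc5)c(OCc5ccccc5)c4O[C@H](c4ccc(OCc5ccccc5)c(OCc5ccccc5)c4)[C@@H]3O)c12
F4 | step 11 | 2',3'-epoxide of F3 (1a,7a-dihydro-7H-oxireno[2,3-b]chromen-7-one core; epoxide face undefined) | O=C1C6OC6(c2ccc(OCc5ccccc5)c(OCc5ccccc5)c2)Oc2c(OCc5ccccc5)c(OCc5ccccc5)cc([C@H]3c4ccc(OCc5ccccc5)c(OCc5ccccc5)c4O[C@H](c4ccc(OCc5ccccc5)c(OCc5ccccc5)c4)[C@@H]3O)c12
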